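## Structural features

The target 17, 2,5-dibromo-3,6-bis(2,3,5-tribromo-4-hydroxyphenoxy)benzene-1,4-diol (C18H6Br8O6), consists of three benzene rings joined in a row by two diaryl ether oxygens, with no side chain and no further ring. Ring B, the central ring, is fully substituted: hydroxyls at C1 and C4, bromines at C2 and C5, aryloxy groups at C3 and C6, so it is a centrosymmetric para-hydroquinone. Rings A and C are identical 2,3,5-tribromo-4-hydroxyphenoxy units, each with its hydroxyl para to the ether oxygen and between two bromines, and each with one hydrogen left at C6. There is no stereocentre, so nothing stereochemical has to be set. The fragile parts are the ring B hydroquinone (oxidised to a bromanil-like quinone, fastest as its anion in air), the four acidic phenols, and the eight C–Br bonds, which exclude hydrogenolysis, late organometallic steps and copper- or palladium-mediated ether couplings. The real difficulty is to make two crowded diaryl ether bonds to a hexasubstituted ring with every bromine already in place, because a late bromination of three phenolic rings could not be steered. The key step uses the fact that C1 and C4 of ring B each lie between an ether carbon (C6, C3) and a bromine carbon (C2, C5): a formyl group at C1 and C4 first makes the neighbouring carbons open to aryloxide substitution and is then exchanged for oxygen.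

## Logic of the disconnections

17 ⇒ 15. No skeletal bond is cut; the two formyl C–O bonds on ring B and the two O–CH3 bonds on rings A and C are reconnected. The reason is that the hydroquinone and the outer phenols should stay masked until the last operation, and that all four masks fall to one acidic reagent. The gain is that 15 cannot be oxidised to a quinone. The demand is that one Lewis acid treatment and an acidic methanol quench, passing through 16, free four hydroxyls without touching the diaryl ethers or the C–Br bonds, and that the free hydroquinone never meets base.

15 ⇒ 13. The C1–O and C4–O bonds of ring B are cut and replaced by C–CHO bonds. The reason is that formyl groups are the only substituents that both activate ring B for ether formation and can afterwards be turned into oxygen. The gain is that a pattern of six heteroatom substituents becomes a symmetric dialdehyde that substitution chemistry can reach. The demand is the hardest of the route: the aryl group must migrate in preference to hydrogen, twice (through 14), at aldehydes hemmed in on both sides on an electron-poor ring.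

13 ⇒ 6 + two of 11. The C3–O and C6–O ether bonds of ring B are cut. The reason is that in 6 each of these carbons carries fluorine ortho to a formyl group, and that the cut is convergent and symmetric. The gain is that the three-ring target falls into two monocyclic pieces that already hold all eight bromines. The demand is that a hindered, weakly basic phenoxide displaces fluoride and not bromide, and does so a second time (through 12) although the first aryloxy group sits para to the remaining C–F bond.

6 ⇒ 1. The two aryl–CHO bonds are cut. The reason is that both hydrogens of 1 lie between fluorine and bromine and are the only acidic sites. The gain is a commercial arene. The demand is that the ortho-haloaryllithiums 2 and 4 stay cold enough not to lose lithium halide, and that the first carbonyl remains masked as 3 and then 5 until work-up.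

11 ⇒ 10. One C–Br bond ortho to the free hydroxyl is cut. The reason is that the hydroxyl directs the electrophile to two equivalent positions, so only one constitution can arise. The gain is a symmetric phenol. The demand is to stop after one bromine.

10 ⇒ 8. The aryl C–O bond is cut and replaced by a C–CHO bond; this is the same formyl-for-oxygen exchange as in the key step, on a simpler ring, and it passes through 9. The gain is a benzaldehyde one step away from a commercial material. The demand is again aryl migration, here with a para methoxy group that its two bromine neighbours twist out of conjugation.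

8 ⇒ 7. The O–CH3 bond is cut. The reason is that the oxygen between the two bromines must be masked before the other oxygen is created. The gain is a cheap starting material. The demand is only the alkylation of a hindered but acidic phenol.

## Other disconnections considered

Alternative 1: The cut falls on the outer side of both ether oxygens, at C4 of rings A and C. In the forward sense the phenoxide of 2,3,4,6-tetrabromophenol A2 would be oxidised at a carbon anode to its phenoxyl radical. The oxygen radical is a very strong acceptor para to C4, so an oxygen of the dianion of bromanilic acid A3 could add there and expel bromide. Two such events would give the quinone A1, 2,5-dibromo-3,6-bis(2,3,5-tribromo-4-hydroxyphenoxy)-1,4-benzoquinone, and a mild reduction would then give 17.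
- In its favour: both components are simple, all eight bromines are present from the start, no protecting group is needed, and substitution at C4 would place the ether para to the hydroxyl as required.
- Against it: the dianion of A3 is a weak, delocalised oxygen nucleophile that must react twice. The radical of A2 has easier fates, namely O–C coupling with a second phenoxide and attack at the ortho C–Br bonds, which are activated in the same way. A1 carries two phenols about as oxidisable as A2 and is itself a bromanil-type acceptor.
- Comparison: in step economy this alternative is clearly the better (two or three operations against seven). In structure it is the equal of the chosen plan, since no late bromination is needed. In mechanism it is much less secure, because the chosen plan uses only two-electron reactions of established types, whereas here the radical substitution would have to be extended to a bromide leaving group and a hydroxyquinone nucleophile.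

Alternative 2: Rings A and C are dismantled altogether, each into a carbene carbon with its vinyl group, an alkyne and one CO. In the forward sense the biscarbene complex A5, in which both ring B ether oxygens carry a vinyl(pentacarbonylchromium)carbene unit, would take up trimethylsilylacetylene A6 and a CO ligand at each unit. This Dötz benzannulation forms three C–C bonds per unit and would give the bis(4-aryloxyphenol) A4.
- In its favour: the para oxygen pattern of rings A and C follows from the mechanism, and the silyl group marks one position ortho to each hydroxyl for ipso-bromination. The hindered ring B–O bonds exist before the outer rings do, so no substitution at a crowded aromatic carbon and no peracid step is needed; on this point the alternative is the better.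
- Against it: aryloxy vinyl carbene complexes are more labile than alkoxy ones, an unsubstituted vinyl carbene tends to polymerise, and two such units would have to be installed on oxygens flanked by methoxy and bromine. The chromium is stoichiometric. After A4 each outer ring still needs three bromines; the third must enter meta to the hydroxyl on an already dibrominated ring, where stopping short of four is uncertain, and the ring B methyl ethers must also be cleaved.
- Comparison: in structure it solves the outer oxygen pattern but postpones six of the eight bromines. In mechanism the annulation type is established, but not for a hindered aryloxy biscarbene. In step economy it is the poorer, at nine or more steps.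

Alternative 3: Ring B is cut at the two C–C bonds between each aryloxy-bearing carbon and the adjacent CH carbon, into two molecules of the oxoaldehyde A7, 2-oxo-3-(2,3,5-tribromo-4-methoxyphenoxy)propanal. In the forward sense two aldol condensations, each joining the aryloxy-bearing carbon of one molecule to the aldehyde carbon of the other, would close ring B as the quinone A8, 2,5-bis(2,3,5-tribromo-4-methoxyphenoxy)-1,4-benzoquinone. Bromination of both quinone CH positions would give A9, reduction the hydroquinone A10, and demethylation 17.
- In its favour: ring B arises at the quinone oxidation level with both oxygens and both ethers in place. The route uses the same phenol 11 as the chosen plan, and it needs no distinction between C–F and C–Br bonds and no organolithium; on these points it is the equal or the better.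
- Against it: A7 is a hydrated, self-condensing α-oxoaldehyde that base can divert by internal hydride shift to an α-hydroxy acid. In the first aldol adduct the tribromophenoxide is a far better leaving group than hydroxide, so loss of the aryloxy group competes with the dehydration that is wanted. The ring B bromines must then be introduced on A8, a vinylogous ester that bromide or HBr can attack at the ether carbons.
- Comparison: in structure it builds ring B where the chosen plan buys it, but it sets two bromines late. In mechanism the dimerisation has relatives in the aldol dimerisation of 1,2-dicarbonyl compounds to 2,5-disubstituted benzoquinones, yet not with a leaving group on the nucleophilic carbon. In step economy it is the poorer: three steps to 11, two to A7 and four more to 17.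

Key step: step 6

Remark: the diaryl ether axes are taken to rotate freely at room temperature, so 17 is treated as achiral; mCPBA is assumed to be dried before use in steps 3 and 6.

## Steps

Step 1
Reactants: 1 1,4-dibromo-2,5-difluorobenzene
Product: 6 2,5-dibromo-3,6-difluoroterephthalaldehyde, via aryllithium 2 (not isolated), via lithium aminoalkoxide 3 (not isolated), via lithiated aminoalkoxide 4 (not isolated), via dilithium bis(aminoalkoxide) 5 (not isolated)
Conditions: LiN(iPr)2 (1.1 equiv), THF, −78 °C; DMF (1.1 equiv), −78 °C; LiN(iPr)2 (1.3 equiv), −78 °C; DMF (2 equiv), −78 °C; then 2 M HCl, −78 °C → rt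
Reagents that add atoms: N,N-dimethylformamide, CN(C)C=O
Why: Directed ortho-metalation and formylation in one flask: the amide base (not an alkyllithium, which would exchange bromine) removes the proton between F and Br to give 2, DMF traps it as the tetrahedral adduct 3, which masks the first carbonyl while the second, equivalent proton is removed (4) and formylated (5); acid then releases both aldehydes, and at −78 °C the ortho-haloaryllithiums should not yet lose LiF or LiBr.

Step 2
Reactants: 7 3,5-dibromo-4-hydroxybenzaldehyde
Product: 8 3,5-dibromo-4-methoxybenzaldehyde
Conditions: MeI, K2CO3, DMF, rt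
Reagents that add atoms: iodomethane, CI
Why: Williamson ether synthesis; the phenol between two bromines is acidic enough for carbonate and the small electrophile reaches the hindered oxygen, while the aldehyde is untouched.

Step 3
Reactants: 8 3,5-dibromo-4-methoxybenzaldehyde
Product: 10 3,5-dibromo-4-methoxyphenol, via aryl formate 9 (not isolated)
Conditions: mCPBA, CH2Cl2, 40 °C; aq. NaHCO3 work-up; then K2CO3 (cat.), MeOH, rt
Reagents that add atoms: 3-chloroperoxybenzoic acid (mCPBA), O=C(OO)c1cccc(Cl)c1
Why: Baeyer–Villiger oxidation of an aryl aldehyde (Dakin type): aryl migration in the peracid adduct should give formate 9, which catalytic carbonate in methanol transesterifies to phenol 10; the para methoxy group supports aryl over hydrogen migration, although its two bromine neighbours weaken that support.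

Step 4
Reactants: 10 3,5-dibromo-4-methoxyphenol
Product: 11 2,3,5-tribromo-4-methoxyphenol
Conditions: NBS (1.0 equiv), TsOH·H2O (10 mol%), MeOH, 0 °C → rt
Reagents that add atoms: N-bromosuccinimide, O=C1CCC(=O)N1Br
Why: Electrophilic aromatic bromination: the free hydroxyl directs to its two equivalent ortho positions, so only one constitution can form, and one equivalent of NBS under acid catalysis in methanol is a known way to stop at the mono-ortho-bromophenol because the first bromine deactivates the ring.

Step 5
Reactants: 6 2,5-dibromo-3,6-difluoroterephthalaldehyde; 11 2,3,5-tribromo-4-methoxyphenol (2.2 equiv)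
Product: 13 2,5-dibromo-3,6-bis(2,3,5-tribromo-4-methoxyphenoxy)terephthalaldehyde, via fluoro monoether 12 (not isolated)
Conditions: Cs2CO3 (2.5 equiv), DMF, 60–80 °C
Reagents that add atoms: none
Why: Nucleophilic aromatic substitution by addition–elimination: each C–F bond of 6 lies ortho to a formyl group that stabilises the anionic adduct, and fluoride leaves far faster than bromide in this mechanism, so both C–Br bonds should stay; 12 should form first and the second fluoride follow more slowly.

Step 6
Reactants: 13 2,5-dibromo-3,6-bis(2,3,5-tribromo-4-methoxyphenoxy)terephthalaldehyde
Product: 15 2,5-dibromo-3,6-bis(2,3,5-tribromo-4-methoxyphenoxy)-1,4-phenylene diformate, via formyl monoformate 14 (not isolated)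
Conditions: mCPBA (4 equiv), Na2HPO4 (solid), CH2Cl2, 0 → 40 °C, exclusion of moisture
Reagents that add atoms: 3-chloroperoxybenzoic acid (mCPBA), O=C(OO)c1cccc(Cl)c1
Why: The peracid adds to each formyl carbon to give a tetrahedral peroxy hemiacetal, and a 1,2-shift of the ring B carbon from carbon to oxygen with loss of 3-chlorobenzoate gives the aryl formate; the closest known type is the Baeyer–Villiger (Dakin type) oxidation of ortho-alkoxy- and ortho-aryloxybenzaldehydes to aryl formates. No ring is closed and no stereocentre is formed, so the only selectivity needed is aryl over hydrogen migration. It should be secured by the lone pair of the ortho aryloxy oxygen, which stabilises positive charge at the migrating carbon, and by the crowding of a formyl group wedged between Br and OAr, which places the aryl group anti to the O–O bond in the adduct and is relieved by migration. The methyl ethers on rings A and C were kept as the protecting groups because they leave these ether oxygens as electron-rich as a peracid-stable mask allows. The first migration is the harder one, since the second formyl group is para and withdraws; in 14 that position holds a formyloxy donor, so the second migration should be easier. Solid buffer and dry conditions keep the formates from hydrolysing, which matters because a freed hydroquinone would be oxidised to the quinone by the peracid. The C–Br bonds and the diaryl ethers are inert to peracid.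

Step 7
Reactants: 15 2,5-dibromo-3,6-bis(2,3,5-tribromo-4-methoxyphenoxy)-1,4-phenylene diformate
Product: 17 2,5-dibromo-3,6-bis(2,3,5-tribromo-4-hydroxyphenoxy)benzene-1,4-diol, via boron aryloxide 16 (not isolated)
Conditions: BBr3 (8 equiv), CH2Cl2, −78 °C → rt; then MeOH, 0 → 40 °C; under Ar
Reagents that add atoms: none
Why: Lewis acid ether cleavage followed by acid-catalysed transesterification: BBr3 cleaves both aryl methyl ethers by bromide attack on the complexed methyl group to give 16, and methanol then frees the phenols and, through the HBr it generates, methanolyses the two aryl formates, so the hydroquinone never meets base or oxidant; should BBr3 cleave the formates directly, the same product results.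

## Compound list

1 | 1,4-dibromo-2,5-difluorobenzene | Fc1cc(Br)c(F)cc1Br | starting material
2 | (3,6-dibromo-2,5-difluorophenyl)lithium | [Li]c1c(F)c(Br)cc(F)c1Br | intermediate
3 | lithium (3,6-dibromo-2,5-difluorophenyl)(dimethylamino)methanolate (racemic, transient) | CN(C)C([O-])c1c(F)c(Br)cc(F)c1Br.[Li+] | intermediate
4 | lithium (3,6-dibromo-2,5-difluoro-4-lithiophenyl)(dimethylamino)methanolate (racemic, transient) | CN(C)C([O-])c1c(F)c(Br)c([Li])c(F)c1Br.[Li+] | intermediate
5 | dilithium (2,5-dibromo-3,6-difluoro-1,4-phenylene)bis[(dimethylamino)methanolate] (mixture of diastereomers, transient) | CN(C)C([O-])c1c(F)c(Br)c(C([O-])N(C)C)c(F)c1Br.[Li+].[Li+] | intermediate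
6 | 2,5-dibromo-3,6-difluoroterephthalaldehyde | O=Cc1c(F)c(Br)c(C=O)c(F)c1Br | intermediate
7 | 3,5-dibromo-4-hydroxybenzaldehyde | O=Cc1cc(Br)c(O)c(Br)c1 | starting material
8 | 3,5-dibromo-4-methoxybenzaldehyde | COc1c(Br)cc(C=O)cc1Br | intermediate
9 | 3,5-dibromo-4-methoxyphenyl formate | COc1c(Br)cc(OC=O)cc1Br | intermediate
10 | 3,5-dibromo-4-methoxyphenol | COc1c(Br)cc(O)cc1Br | intermediate
11 | 2,3,5-tribromo-4-methoxyphenol | COc1c(Br)cc(O)c(Br)c1Br | intermediate
12 | 2,5-dibromo-3-fluoro-6-(2,3,5-tribromo-4-methoxyphenoxy)terephthalaldehyde | O=Cc1c(Br)c(F)c(C=O)c(Br)c1Oc1cc(Br)c(OC)c(Br)c1Br | intermediate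
13 | 2,5-dibromo-3,6-bis(2,3,5-tribromo-4-methoxyphenoxy)terephthalaldehyde | O=Cc1c(Br)c(Oc2cc(Br)c(OC)c(Br)c2Br)c(C=O)c(Br)c1Oc1cc(Br)c(OC)c(Br)c1Br | intermediate
14 | 2,5-dibromo-4-formyl-3,6-bis(2,3,5-tribromo-4-methoxyphenoxy)phenyl formate | O=COc1c(Br)c(Oc2cc(Br)c(OC)c(Br)c2Br)c(C=O)c(Br)c1Oc1cc(Br)c(OC)c(Br)c1Br | intermediate
15 | 2,5-dibromo-3,6-bis(2,3,5-tribromo-4-methoxyphenoxy)-1,4-phenylene diformate | O=COc1c(Br)c(Oc2cc(Br)c(OC)c(Br)c2Br)c(OC=O)c(Br)c1Oc1cc(Br)c(OC)c(Br)c1Br | intermediate
16 | 2,5-dibromo-3,6-bis{2,3,5-tribromo-4-[(dibromoboranyl)oxy]phenoxy}-1,4-phenylene diformate | O=COc1c(Br)c(Oc2cc(Br)c(OB(Br)Br)c(Br)c2Br)c(OC=O)c(Br)c1Oc1cc(Br)c(OB(Br)Br)c(Br)c1Br | intermediate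
17 | 2,5-dibromo-3,6-bis(2,3,5-tribromo-4-hydroxyphenoxy)benzene-1,4-diol | Oc1c(Br)cc(Oc2c(O)c(Br)c(Oc3cc(Br)c(O)c(Br)c3Br)c(O)c2Br)c(Br)c1Br | target

## Step count and least certain steps

Total step count: 7. Longest linear sequence: 6 steps (steps 2, 3, 4, 5, 6, 7, from 7 to 17); the other branch runs through steps 1, 5, 6, 7.

Step 6 (key step). The most likely failure is hydrogen migration (or proton loss) in the peracid adduct, so that a formyl group is over-oxidised to a carboxyl group. This is most probable at the first formyl group, while the second still withdraws from the para position and the ring carries two bromines. A second danger is early hydrolysis of a formate, after which the freed hydroquinone would be oxidised. The fallback sets out from 13 and changes the migrating competition from aryl against hydrogen to aryl against methyl. MeMgBr (THF, −40 °C) should add to both formyl groups and give the diol 1,1'-[2,5-dibromo-3,6-bis(2,3,5-tribromo-4-methoxyphenoxy)-1,4-phenylene]diethanol F1. Dess–Martin periodinane should oxidise it to the diketone 1,1'-[2,5-dibromo-3,6-bis(2,3,5-tribromo-4-methoxyphenoxy)-1,4-phenylene]diethanone F2. Baeyer–Villiger oxidation with CF3CO3H (from (CF3CO)2O and urea·H2O2, Na2HPO4, CH2Cl2) should then give the diacetate 2,5-dibromo-3,6-bis(2,3,5-tribromo-4-methoxyphenoxy)-1,4-phenylene diacetate F3, because methyl is the poorest migrating group and even electron-poor aryl methyl ketones give aryl acetates. F3 is treated as in step 7 (BBr3, then methanol with warming), which cleaves aryl acetates and methyl ethers alike, and the route is rejoined at 17.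

Step 5. The second fluoride displacement may stall, because the first aryloxy group is para to the remaining C–F bond and the phenoxide is hindered and weakly basic. Forcing the reaction invites attack at the C–Br bonds ortho to formyl, or base-induced consumption of the aldehydes. The fallback sets out from 6 and exchanges the activating group for a smaller one that is inert to base. Condensation with hydroxylamine and dehydration in one flask (NH2OH·HCl, HCO2Na, HCO2H, reflux) should give 2,5-dibromo-3,6-difluoroterephthalonitrile F4. Substitution with 11 (Cs2CO3, DMF, up to 100 °C) should give 2,5-dibromo-3,6-bis(2,3,5-tribromo-4-methoxyphenoxy)terephthalonitrile F5. Reduction with iBu2AlH (toluene, −78 → 0 °C) and acidic hydrolysis of the imine should return the route to 13.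

Step 1. The adduct 3 may precipitate or revert to free aldehyde before the second metalation, so that the second formylation is incomplete or the amide base adds to the carbonyl. The longer life of the ortho-haloaryllithiums in a two-stage protocol also gives more time for loss of lithium halide and for bromine migration. The fallback sets out from 1 and replaces the transient mask by a covalent one with isolation at each stage. A single metalation–formylation (through 2 and 3) should give 3,6-dibromo-2,5-difluorobenzaldehyde F6. Ethylene glycol and TsOH (toluene, water removal) should give 2-(3,6-dibromo-2,5-difluorophenyl)-1,3-dioxolane F7. A second metalation–formylation should give 2,5-dibromo-4-(1,3-dioxolan-2-yl)-3,6-difluorobenzaldehyde F8, and aqueous HCl in THF should return the route to 6.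

Step 3. Hydrogen migration may compete, giving the benzoic acid, because the methoxy group is twisted out of conjugation by its two bromine neighbours and the ring carries two inductively withdrawing bromines meta to the migrating carbon. The fallback sets out from 8 and again replaces hydrogen by methyl as the competing group. MeMgBr should give 1-(3,5-dibromo-4-methoxyphenyl)ethanol F9, and Dess–Martin periodinane 1-(3,5-dibromo-4-methoxyphenyl)ethanone F10. Baeyer–Villiger oxidation with CF3CO3H should give 3,5-dibromo-4-methoxyphenyl acetate F11, and K2CO3 in methanol should return the route to 10.

## Further compounds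

F1 | step 6 | 1,1'-[2,5-dibromo-3,6-bis(2,3,5-tribromo-4-methoxyphenoxy)-1,4-phenylene]diethanol (mixture of diastereomers) | CC(O)c1c(Br)c(Oc2cc(Br)c(OC)c(Br)c2Br)c(C(C)O)c(Br)c1Oc1cc(Br)c(OC)c(Br)c1Br
F2 | step 6 | 1,1'-[2,5-dibromo-3,6-bis(2,3,5-tribromo-4-methoxyphenoxy)-1,4-phenylene]diethanone | CC(=O)c1c(Br)c(Oc2cc(Br)c(OC)c(Br)c2Br)c(C(C)=O)c(Br)c1Oc1cc(Br)c(OC)c(Br)c1Br
F3 | step 6 | 2,5-dibromo-3,6-bis(2,3,5-tribromo-4-methoxyphenoxy)-1,4-phenylene diacetate | CC(=O)Oc1c(Br)c(Oc2cc(Br)c(OC)c(Br)c2Br)c(OC(C)=O)c(Br)c1Oc1cc(Br)c(OC)c(Br)c1Br
F4 | step 5 | 2,5-dibromo-3,6-difluoroterephthalonitrile | N#Cc1c(F)c(Br)c(C#N)c(F)c1Br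
F5 | step 5 | 2,5-dibromo-3,6-bis(2,3,5-tribromo-4-methoxyphenoxy)terephthalonitrile | N#Cc1c(Br)c(Oc2cc(Br)c(OC)c(Br)c2Br)c(C#N)c(Br)c1Oc1cc(Br)c(OC)c(Br)c1Br
F6 | step 1 | 3,6-dibromo-2,5-difluorobenzaldehyde | O=Cc1c(F)c(Br)cc(F)c1Br
F7 | step 1 | 2-(3,6-dibromo-2,5-difluorophenyl)-1,3-dioxolane | Fc1cc(Br)c(F)c(C2OCCO2)c1Br
F8 | step 1 | 2,5-dibromo-4-(1,3-dioxolan-2-yl)-3,6-difluorobenzaldehyde | O=Cc1c(F)c(Br)c(C2OCCO2)c(F)c1Br
F9 | step 3 | 1-(3,5-dibromo-4-methoxyphenyl)ethanol (racemic) | CC(O)c1cc(Br)c(OC)c(Br)c1
F10 | step 3 | 1-(3,5-dibromo-4-methoxyphenyl)ethanone | CC(=O)c1cc(Br)c(OC)c(Br)c1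
F11 | step 3 | 3,5-dibromo-4-methoxyphenyl acetate | CC(=O)Oc1cc(Br)c(OC)c(Br)c1
A1 | alternative 1 | 2,5-dibromo-3,6-bis(2,3,5-tribromo-4-hydroxyphenoxy)-1,4-benzoquinone | O=C1C(Br)=C(Oc2cc(Br)c(O)c(Br)c2Br)C(=O)C(Br)=C1Oc1cc(Br)c(O)c(Br)c1Br
A2 | alternative 1 | 2,3,4,6-tetrabromophenol | Oc1c(Br)cc(Br)c(Br)c1Br
A3 | alternative 1 | bromanilic acid (2,5-dibromo-3,6-dihydroxy-1,4-benzoquinone) | O=C1C(Br)=C(O)C(=O)C(Br)=C1O
A4 | alternative 2 | 4,4'-[(2,5-dibromo-3,6-dimethoxy-1,4-phenylene)bis(oxy)]bis[2-(trimethylsilyl)phenol] | COc1c(Oc2ccc(O)c([Si](C)(C)C)c2)c(Br)c(OC)c(Oc2ccc(O)c([Si](C)(C)C)c2)c1Br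
A5 | alternative 2 | [(2,5-dibromo-3,6-dimethoxy-1,4-phenylene)bis(oxy)]bis[(vinyl)methylidene]bis(pentacarbonylchromium) | C=CC(Oc1c(OC)c(Br)c(OC(C=C)=[Cr](=C=O)(=C=O)(=C=O)(=C=O)=C=O)c(OC)c1Br)=[Cr](=C=O)(=C=O)(=C=O)(=C=O)=C=O
A6 | alternative 2 | trimethylsilylacetylene | C#C[Si](C)(C)C
A7 | alternative 3 | 2-oxo-3-(2,3,5-tribromo-4-methoxyphenoxy)propanal | O=CC(=O)COc1cc(Br)c(OC)c(Br)c1Br
A8 | alternative 3 | 2,5-bis(2,3,5-tribromo-4-methoxyphenoxy)-1,4-benzoquinone | O=C1C=C(Oc2cc(Br)c(OC)c(Br)c2Br)C(=O)C=C1Oc1cc(Br)c(OC)c(Br)c1Br
A9 | alternative 3 | 2,5-dibromo-3,6-bis(2,3,5-tribromo-4-methoxyphenoxy)-1,4-benzoquinone | O=C1C(Br)=C(Oc2cc(Br)c(OC)c(Br)c2Br)C(=O)C(Br)=C1Oc1cc(Br)c(OC)c(Br)c1Br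
A10 | alternative 3 | 2,5-dibromo-3,6-bis(2,3,5-tribromo-4-methoxyphenoxy)benzene-1,4-diol | COc1c(Br)cc(Oc2c(O)c(Br)c(Oc3cc(Br)c(OC)c(Br)c3Br)c(O)c2Br)c(Br)c1Br
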